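**Retrosynthetic overview**
1. The aryl–C(=O) bond is made last: 2,4,6-trimethoxyphenyllithium adds to cyclohexenecarbaldehyde 16, followed by oxidation and chelation-controlled mono-O-demethylation. Both aromatic rings are bought, not built.
2. The prenyl group, the C2 stereocentre and the C3=C4 alkene come from a Johnson–Claisen rearrangement of cyclohexenol 9 (1,3-chirality transfer), then ester → aldehyde → Wittig.
3. The carbinol of 9 comes from a ketoreductase reduction of enone 7; 7 comes from vinylogous ester 5 by Stork–Danheiser transposition.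
4. The only ring formed is the cyclohexane ring (step 2), by Claisen cyclisation of keto diester 3. Compound 3 comes from an organocatalytic asymmetric Michael addition of dimethyl malonate 1 to enone 2, which sets C6.

Assumption: 2 is bought as the E isomer, and the (S,S) antipode of the step 1 catalyst is taken to be the one giving (R)-3; if the first run shows the opposite sense, the (R,R) catalyst is used.

Ring positions C1–C6 in the text are those of the target: C1 carries the acyl group, C2 the prenyl group, C3 the methyl group, C6 the phenyl group.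

**Step 1**
Reactants: 1 dimethyl malonate; 2 (E)-1-phenylpent-1-en-3-one
Product: 3 dimethyl 2-[(1R)-3-oxo-1-phenylpentyl]propanedioate
Conditions: 1 (2 equiv), N-[(1S,2S)-2-amino-1,2-diphenylethyl]-N'-[3,5-bis(trifluoromethyl)phenyl]thiourea (10 mol %), PhCO2H (10 mol %), toluene, rt, 48–72 h
Reagents that add atoms: none
Why: Organocatalytic asymmetric Michael addition, in which the primary amine forms a chiral iminium ion with the enone while the thiourea binds the malonate, so attack occurs on one face of the β-carbon and sets the benzylic stereocentre (future C6) as R.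

**Step 2**
Reactants: 3 dimethyl 2-[(1R)-3-oxo-1-phenylpentyl]propanedioate
Product: 4 methyl (1S,6R)-4-hydroxy-3-methyl-2-oxo-6-phenylcyclohex-3-ene-1-carboxylate
Conditions: NaOMe (1.5 equiv), MeOH, 0 °C → rt; then cold 1 M HCl to pH 2
Reagents that add atoms: none
Why: Intramolecular Claisen (Dieckmann-type) condensation of the ethyl-ketone enolate onto a malonate ester closes the only possible six-membered ring and is driven by dione enolate formation, while C1, lying between two carbonyls, equilibrates to the trans arrangement with phenyl and the low temperature limits retro-Michael erosion at C6.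

**Step 3**
Reactants: 4 methyl (1S,6R)-4-hydroxy-3-methyl-2-oxo-6-phenylcyclohex-3-ene-1-carboxylate
Product: 5 methyl (1S,6R)-4-methoxy-3-methyl-2-oxo-6-phenylcyclohex-3-ene-1-carboxylate
Conditions: HC(OMe)3 (3 equiv), TsOH·H2O (5 mol %), MeOH, rt → 40 °C
Reagents that add atoms: trimethyl orthoformate, COC(OC)OC; methanol, CO
Why: Acid-catalysed enol etherification (vinylogous ester formation) under thermodynamic control occurs at the unhindered carbonyl remote from the ester, leaving the β-keto ester carbonyl for the transposition, and no stereocentre is touched.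

**Step 4**
Reactants: 5 methyl (1S,6R)-4-methoxy-3-methyl-2-oxo-6-phenylcyclohex-3-ene-1-carboxylate
Product: 7 (4R,5R)-4-(hydroxymethyl)-2-methyl-5-phenylcyclohex-2-en-1-one, via diol enol ether 6 (not isolated)
Conditions: LiAlH4 (2.5 equiv), THF, 0 °C → rt; then 1 M HCl, THF, rt
Reagents that add atoms: water, O
Why: Stork–Danheiser enone transposition, in which hydride reduces the ester to CH2OH and the vinylogous-ester carbonyl to an allylic alcohol and aqueous acid then hydrolyses the enol ether with loss of that hydroxyl, carrying the two trans ring stereocentres over unchanged.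

**Step 5**
Reactants: 7 (4R,5R)-4-(hydroxymethyl)-2-methyl-5-phenylcyclohex-2-en-1-one
Product: 8 (1R,4R,5R)-4-(hydroxymethyl)-2-methyl-5-phenylcyclohex-2-en-1-ol
Conditions: ketoreductase (NADPH-dependent, picked from a screening panel for the (1R)-alcohol), NADP+ (cat.), i-PrOH (10 vol %), DMSO (5 vol %), potassium phosphate buffer pH 7.0, 30 °C
Reagents that add atoms: none
Why: Biocatalytic carbonyl reduction by a ketoreductase (alcohol dehydrogenase class) delivers the NADPH hydride to one face of the C=O under catalyst control without touching the C=C, giving the pseudo-axial (1R)-carbinol trans to phenyl that axial attack by simple hydride reagents does not give.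

**Step 6**
Reactants: 8 (1R,4R,5R)-4-(hydroxymethyl)-2-methyl-5-phenylcyclohex-2-en-1-ol
Product: 9 (1R,4R,5R)-4-({[tert-butyl(diphenyl)silyl]oxy}methyl)-2-methyl-5-phenylcyclohex-2-en-1-ol
Conditions: TBDPSCl (1.05 equiv), imidazole (2 equiv), CH2Cl2, 0 °C
Reagents that add atoms: tert-butyl(chloro)diphenylsilane, CC(C)(C)[Si](Cl)(c1ccccc1)c1ccccc1
Why: Silyl ether formation is selective for the unhindered primary hydroxyl over the pseudo-axial secondary allylic one, which has to stay free for the rearrangement.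

**Step 7**
Reactants: 9 (1R,4R,5R)-4-({[tert-butyl(diphenyl)silyl]oxy}methyl)-2-methyl-5-phenylcyclohex-2-en-1-ol
Product: 12 ethyl 2-[(1S,5R,6R)-6-({[tert-butyl(diphenyl)silyl]oxy}methyl)-2-methyl-5-phenylcyclohex-2-en-1-yl]acetate, via mixed orthoester 10 (not isolated), via ketene acetal 11 (not isolated)
Conditions: MeC(OEt)3 (8 equiv), EtCO2H (0.1 equiv), 140 °C, EtOH distilled off
Reagents that add atoms: triethyl orthoacetate, CCOC(C)(OCC)OCC
Why: Johnson–Claisen rearrangement, in which the ketene acetal on the pseudo-axial oxygen undergoes a suprafacial [3,3] shift that delivers CH2CO2Et to the far allyl terminus on the face the oxygen leaves (cis to CH2OSi, trans to phenyl), setting the future C2 stereocentre and moving the alkene to its final trisubstituted position.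

**Step 8**
Reactants: 12 ethyl 2-[(1S,5R,6R)-6-({[tert-butyl(diphenyl)silyl]oxy}methyl)-2-methyl-5-phenylcyclohex-2-en-1-yl]acetate
Product: 13 2-[(1S,5R,6R)-6-({[tert-butyl(diphenyl)silyl]oxy}methyl)-2-methyl-5-phenylcyclohex-2-en-1-yl]acetaldehyde
Conditions: i-Bu2AlH (1.1 equiv), CH2Cl2, −78 °C, 1 h; aqueous work-up
Reagents that add atoms: none
Why: Partial ester reduction with DIBAL-H works because the aluminium hemiacetal is stable at −78 °C and collapses to the aldehyde only on work-up, with alkene, silyl ether and stereocentres untouched.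

**Step 9**
Reactants: 13 2-[(1S,5R,6R)-6-({[tert-butyl(diphenyl)silyl]oxy}methyl)-2-methyl-5-phenylcyclohex-2-en-1-yl]acetaldehyde
Product: 14 tert-butyl{[(1R,2S,6R)-3-methyl-2-(3-methylbut-2-en-1-yl)-6-phenylcyclohex-3-en-1-yl]methoxy}diphenylsilane
Conditions: isopropyltriphenylphosphonium iodide (1.5 equiv), n-BuLi (1.4 equiv), THF, 0 °C; then 13, −78 °C → rt
Reagents that add atoms: isopropyltriphenylphosphonium iodide, CC(C)[P+](c1ccccc1)(c1ccccc1)c1ccccc1.[I-]
Why: Wittig olefination with the non-stabilised isopropylidene ylide turns CH2CHO into the prenyl side chain, with no E/Z issue because the new alkene carbon carries two methyl groups.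

**Step 10**
Reactants: 14 tert-butyl{[(1R,2S,6R)-3-methyl-2-(3-methylbut-2-en-1-yl)-6-phenylcyclohex-3-en-1-yl]methoxy}diphenylsilane
Product: 15 [(1R,2S,6R)-3-methyl-2-(3-methylbut-2-en-1-yl)-6-phenylcyclohex-3-en-1-yl]methanol
Conditions: n-Bu4NF (1.5 equiv), THF, rt
Reagents that add atoms: none
Why: Fluoride-driven desilylation (strong Si–F bond) frees the primary alcohol without affecting alkenes or stereocentres.

**Step 11**
Reactants: 15 [(1R,2S,6R)-3-methyl-2-(3-methylbut-2-en-1-yl)-6-phenylcyclohex-3-en-1-yl]methanol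
Product: 16 (1R,2S,6R)-3-methyl-2-(3-methylbut-2-en-1-yl)-6-phenylcyclohex-3-ene-1-carbaldehyde
Conditions: Dess–Martin periodinane (1.3 equiv), pyridine (3 equiv), CH2Cl2, 0 °C → rt; used at once
Reagents that add atoms: none
Why: Dess–Martin oxidation gives the aldehyde under buffered, near-neutral conditions, so the α-stereocentre C1 is not epimerised.

**Step 12**
Reactants: 16 (1R,2S,6R)-3-methyl-2-(3-methylbut-2-en-1-yl)-6-phenylcyclohex-3-ene-1-carbaldehyde; 17 1,3,5-trimethoxybenzene
Product: 19 [(1R,2S,6R)-3-methyl-2-(3-methylbut-2-en-1-yl)-6-phenylcyclohex-3-en-1-yl](2,4,6-trimethoxyphenyl)methanol as a mixture of carbinol epimers, via 2,4,6-trimethoxyphenyllithium 18 (not isolated)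
Conditions: 17 (1.6 equiv), n-BuLi (1.5 equiv), THF, 0 °C → rt, 1 h; then 16, −78 °C → 0 °C; H2O quench
Reagents that add atoms: none
Why: Directed ortho-lithiation of the threefold-symmetric arene gives a single aryllithium, which undergoes 1,2-addition to the aldehyde at low temperature faster than it enolises it, and the new carbinol centre is removed in the next step.

**Step 13**
Reactants: 19 [(1R,2S,6R)-3-methyl-2-(3-methylbut-2-en-1-yl)-6-phenylcyclohex-3-en-1-yl](2,4,6-trimethoxyphenyl)methanol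
Product: 20 [(1R,2S,6R)-3-methyl-2-(3-methylbut-2-en-1-yl)-6-phenylcyclohex-3-en-1-yl](2,4,6-trimethoxyphenyl)methanone
Conditions: Dess–Martin periodinane (1.5 equiv), pyridine (4 equiv), CH2Cl2, 0 °C → rt
Reagents that add atoms: none
Why: Dess–Martin oxidation of the electron-rich benzylic alcohol to the aryl ketone under pyridine buffering avoids acid, which would ionise the carbinol, and leaves the ring stereocentres untouched.

**Step 14**
Reactants: 20 [(1R,2S,6R)-3-methyl-2-(3-methylbut-2-en-1-yl)-6-phenylcyclohex-3-en-1-yl](2,4,6-trimethoxyphenyl)methanone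
Product: 21 (2-hydroxy-4,6-dimethoxyphenyl)[(1R,2S,6R)-3-methyl-2-(3-methylbut-2-en-1-yl)-6-phenylcyclohex-3-en-1-yl]methanone
Conditions: BCl3 (1.5 equiv, 1 M in CH2Cl2), CH2Cl2, −78 °C → 0 °C; then H2O
Reagents that add atoms: none
Why: Chelation-controlled Lewis acid ether cleavage, in which BCl3 binds the ketone oxygen and one ortho-methoxy oxygen in a six-membered chelate and cleaves only that methyl ether (the two ortho groups are equivalent, the para one is not chelated), revealing the hydrogen-bonded phenol.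

**Compound list**
1 | dimethyl malonate | COC(=O)CC(=O)OC | starting material
2 | (E)-1-phenylpent-1-en-3-one | CCC(=O)/C=C/c1ccccc1 | starting material
3 | dimethyl 2-[(1R)-3-oxo-1-phenylpentyl]propanedioate | CCC(=O)C[C@H](C(C(=O)OC)C(=O)OC)c1ccccc1 | intermediate
4 | methyl (1S,6R)-4-hydroxy-3-methyl-2-oxo-6-phenylcyclohex-3-ene-1-carboxylate (enol form of the 2,4-dione) | COC(=O)[C@@H]1C(=O)C(C)=C(O)C[C@H]1c1ccccc1 | intermediate
5 | methyl (1S,6R)-4-methoxy-3-methyl-2-oxo-6-phenylcyclohex-3-ene-1-carboxylate | COC(=O)[C@@H]1C(=O)C(C)=C(OC)C[C@H]1c1ccccc1 | intermediate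
6 | (5R,6R)-6-(hydroxymethyl)-3-methoxy-2-methyl-5-phenylcyclohex-2-en-1-ol, both C1 epimers | OC[C@@H]1C(O)C(C)=C(OC)C[C@H]1c1ccccc1 | intermediate (not isolated)
7 | (4R,5R)-4-(hydroxymethyl)-2-methyl-5-phenylcyclohex-2-en-1-one | OC[C@@H]1C=C(C)C(=O)C[C@H]1c1ccccc1 | intermediate
8 | (1R,4R,5R)-4-(hydroxymethyl)-2-methyl-5-phenylcyclohex-2-en-1-ol | OC[C@@H]1C=C(C)[C@H](O)C[C@H]1c1ccccc1 | intermediate
9 | (1R,4R,5R)-4-({[tert-butyl(diphenyl)silyl]oxy}methyl)-2-methyl-5-phenylcyclohex-2-en-1-ol | CC(C)(C)[Si](c1ccccc1)(c1ccccc1)OC[C@@H]1C=C(C)[C@H](O)C[C@H]1c1ccccc1 | intermediate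
10 | mixed orthoester of 9: the C1 oxygen carries C(CH3)(OEt)2, ring stereocentres as in 9 | CC(C)(C)[Si](c1ccccc1)(c1ccccc1)OC[C@@H]1C=C(C)[C@H](OC(C)(OCC)OCC)C[C@H]1c1ccccc1 | intermediate (not isolated)
11 | ketene acetal of 9: the C1 oxygen carries C(=CH2)OEt, ring stereocentres as in 9 | CC(C)(C)[Si](c1ccccc1)(c1ccccc1)OC[C@@H]1C=C(C)[C@H](OC(=C)OCC)C[C@H]1c1ccccc1 | intermediate (not isolated)
12 | ethyl 2-[(1S,5R,6R)-6-({[tert-butyl(diphenyl)silyl]oxy}methyl)-2-methyl-5-phenylcyclohex-2-en-1-yl]acetate | CC(C)(C)[Si](c1ccccc1)(c1ccccc1)OC[C@@H]1[C@H](CC(=O)OCC)C(C)=CC[C@H]1c1ccccc1 | intermediate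
13 | 2-[(1S,5R,6R)-6-({[tert-butyl(diphenyl)silyl]oxy}methyl)-2-methyl-5-phenylcyclohex-2-en-1-yl]acetaldehyde | CC(C)(C)[Si](c1ccccc1)(c1ccccc1)OC[C@@H]1[C@H](CC=O)C(C)=CC[C@H]1c1ccccc1 | intermediate
14 | tert-butyl{[(1R,2S,6R)-3-methyl-2-(3-methylbut-2-en-1-yl)-6-phenylcyclohex-3-en-1-yl]methoxy}diphenylsilane | CC(C)(C)[Si](c1ccccc1)(c1ccccc1)OC[C@@H]1[C@H](CC=C(C)C)C(C)=CC[C@H]1c1ccccc1 | intermediate
15 | [(1R,2S,6R)-3-methyl-2-(3-methylbut-2-en-1-yl)-6-phenylcyclohex-3-en-1-yl]methanol | OC[C@@H]1[C@H](CC=C(C)C)C(C)=CC[C@H]1c1ccccc1 | intermediate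
16 | (1R,2S,6R)-3-methyl-2-(3-methylbut-2-en-1-yl)-6-phenylcyclohex-3-ene-1-carbaldehyde | O=C[C@@H]1[C@H](CC=C(C)C)C(C)=CC[C@H]1c1ccccc1 | intermediate
17 | 1,3,5-trimethoxybenzene | COc1cc(OC)cc(OC)c1 | starting material
18 | 2,4,6-trimethoxyphenyllithium | [Li]c1c(OC)cc(OC)cc1OC | intermediate (not isolated)
19 | [(1R,2S,6R)-3-methyl-2-(3-methylbut-2-en-1-yl)-6-phenylcyclohex-3-en-1-yl](2,4,6-trimethoxyphenyl)methanol, both carbinol epimers | COc1cc(OC)c(C(O)[C@@H]2[C@H](CC=C(C)C)C(C)=CC[C@H]2c2ccccc2)c(OC)c1 | intermediate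
20 | [(1R,2S,6R)-3-methyl-2-(3-methylbut-2-en-1-yl)-6-phenylcyclohex-3-en-1-yl](2,4,6-trimethoxyphenyl)methanone | COc1cc(OC)c(C(=O)[C@@H]2[C@H](CC=C(C)C)C(C)=CC[C@H]2c2ccccc2)c(OC)c1 | intermediate
21 | (2-hydroxy-4,6-dimethoxyphenyl)[(1R,2S,6R)-3-methyl-2-(3-methylbut-2-en-1-yl)-6-phenylcyclohex-3-en-1-yl]methanone | COc1cc(O)c(C(=O)[C@@H]2[C@H](CC=C(C)C)C(C)=CC[C@H]2c2ccccc2)c(OC)c1 | target

**Step count and weak points**
Total steps: 14. Longest linear sequence: 14 steps (1 and 2 to 21; 17 enters at step 12).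

Most likely to fail, step 2: under methoxide the Michael adduct can equilibrate by retro-Michael/Michael reaction and lose ee before it cyclises. The fallback sets out from 3 and comes back at 7; it closes the ring by an acid-mediated aldol condensation, so no base ever meets a retro-Michael-prone species, and it also bypasses steps 3 and 4. The ketone of 3 is masked with ethylene glycol (TsOH, toluene, Dean–Stark) to give dimethyl 2-[(1R)-2-(2-ethyl-1,3-dioxolan-2-yl)-1-phenylethyl]propanedioate F1. LiAlH4 reduces this to 2-[(1R)-2-(2-ethyl-1,3-dioxolan-2-yl)-1-phenylethyl]propane-1,3-diol F2. Monosilylation (NaH, TBDPSCl, THF) gives 3-{[tert-butyl(diphenyl)silyl]oxy}-2-[(1R)-2-(2-ethyl-1,3-dioxolan-2-yl)-1-phenylethyl]propan-1-ol F3 as both epimers at the new centre. Dess–Martin oxidation gives (3R)-2-({[tert-butyl(diphenyl)silyl]oxy}methyl)-4-(2-ethyl-1,3-dioxolan-2-yl)-3-phenylbutanal F4. TsOH in wet acetone removes the ketal to give (3R)-2-({[tert-butyl(diphenyl)silyl]oxy}methyl)-5-oxo-3-phenylheptanal F5, which is not isolated. Warming F5 with TsOH in toluene (80 °C) closes the ring by intramolecular aldol condensation to (4R,5R)-4-({[tert-butyl(diphenyl)silyl]oxy}methyl)-2-methyl-5-phenylcyclohex-2-en-1-one F6; the enolisable aldehyde α-centre funnels to the trans product. n-Bu4NF then gives 7.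

Most likely to fail, step 5: no ketoreductase in the panel may combine useful activity on this hindered enone with the required facial sense. The fallback sets out from 7 and comes back at 9; it uses substrate-controlled reduction followed by inversion. NaBH4/CeCl3·7H2O (MeOH, −78 °C) gives the cis alcohol (1S,4R,5R)-4-(hydroxymethyl)-2-methyl-5-phenylcyclohex-2-en-1-ol F7. TBDPSCl/imidazole silylates the primary hydroxyl to (1S,4R,5R)-4-({[tert-butyl(diphenyl)silyl]oxy}methyl)-2-methyl-5-phenylcyclohex-2-en-1-ol F8. Mitsunobu inversion (4-nitrobenzoic acid, PPh3, DIAD, THF) gives (1R,4R,5R)-4-({[tert-butyl(diphenyl)silyl]oxy}methyl)-2-methyl-5-phenylcyclohex-2-en-1-yl 4-nitrobenzoate F9. K2CO3 in MeOH then gives 9.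

Most likely to fail, step 14: BCl3 and the HCl it releases may attack the two trisubstituted alkenes. The fallback sets out from 16 and comes back at 21; it carries the phenol as a MOM ether instead of demethylating at the end. 3,5-Dimethoxyphenol is protected (MOMCl, i-Pr2NEt, CH2Cl2) as 1,3-dimethoxy-5-(methoxymethoxy)benzene F10. n-BuLi (THF, 0 °C) lithiates it between the OMOM and an OMe group to give [2,4-dimethoxy-6-(methoxymethoxy)phenyl]lithium F11. Addition to 16 at −78 °C gives [2,4-dimethoxy-6-(methoxymethoxy)phenyl][(1R,2S,6R)-3-methyl-2-(3-methylbut-2-en-1-yl)-6-phenylcyclohex-3-en-1-yl]methanol F12. Dess–Martin oxidation with pyridine gives [2,4-dimethoxy-6-(methoxymethoxy)phenyl][(1R,2S,6R)-3-methyl-2-(3-methylbut-2-en-1-yl)-6-phenylcyclohex-3-en-1-yl]methanone F13. HCl in MeOH (40 °C) removes the MOM group to give 21.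

**Further compounds**
F1 | step 2 | dimethyl 2-[(1R)-2-(2-ethyl-1,3-dioxolan-2-yl)-1-phenylethyl]propanedioate | CCC1(OCCO1)C[C@H](C(C(=O)OC)C(=O)OC)c1ccccc1
F2 | step 2 | 2-[(1R)-2-(2-ethyl-1,3-dioxolan-2-yl)-1-phenylethyl]propane-1,3-diol | CCC1(OCCO1)C[C@H](C(CO)CO)c1ccccc1
F3 | step 2 | 3-{[tert-butyl(diphenyl)silyl]oxy}-2-[(1R)-2-(2-ethyl-1,3-dioxolan-2-yl)-1-phenylethyl]propan-1-ol, both C2 epimers | CCC1(OCCO1)C[C@H](C(CO)CO[Si](c1ccccc1)(c1ccccc1)C(C)(C)C)c1ccccc1
F4 | step 2 | (3R)-2-({[tert-butyl(diphenyl)silyl]oxy}methyl)-4-(2-ethyl-1,3-dioxolan-2-yl)-3-phenylbutanal, both C2 epimers | CCC1(OCCO1)C[C@H](C(C=O)CO[Si](c1ccccc1)(c1ccccc1)C(C)(C)C)c1ccccc1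
F5 | step 2 | (3R)-2-({[tert-butyl(diphenyl)silyl]oxy}methyl)-5-oxo-3-phenylheptanal, both C2 epimers | CCC(=O)C[C@H](C(C=O)CO[Si](c1ccccc1)(c1ccccc1)C(C)(C)C)c1ccccc1
F6 | step 2 | (4R,5R)-4-({[tert-butyl(diphenyl)silyl]oxy}methyl)-2-methyl-5-phenylcyclohex-2-en-1-one | CC(C)(C)[Si](c1ccccc1)(c1ccccc1)OC[C@@H]1C=C(C)C(=O)C[C@H]1c1ccccc1
F7 | step 5 | (1S,4R,5R)-4-(hydroxymethyl)-2-methyl-5-phenylcyclohex-2-en-1-ol | OC[C@@H]1C=C(C)[C@@H](O)C[C@H]1c1ccccc1
F8 | step 5 | (1S,4R,5R)-4-({[tert-butyl(diphenyl)silyl]oxy}methyl)-2-methyl-5-phenylcyclohex-2-en-1-ol | CC(C)(C)[Si](c1ccccc1)(c1ccccc1)OC[C@@H]1C=C(C)[C@@H](O)C[C@H]1c1ccccc1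
F9 | step 5 | (1R,4R,5R)-4-({[tert-butyl(diphenyl)silyl]oxy}methyl)-2-methyl-5-phenylcyclohex-2-en-1-yl 4-nitrobenzoate | CC(C)(C)[Si](c1ccccc1)(c1ccccc1)OC[C@@H]1C=C(C)[C@H](OC(=O)c2ccc(cc2)[N+](=O)[O-])C[C@H]1c1ccccc1
F10 | step 14 | 1,3-dimethoxy-5-(methoxymethoxy)benzene | COCOc1cc(OC)cc(OC)c1
F11 | step 14 | [2,4-dimethoxy-6-(methoxymethoxy)phenyl]lithium | [Li]c1c(OC)cc(OC)cc1OCOC
F12 | step 14 | [2,4-dimethoxy-6-(methoxymethoxy)phenyl][(1R,2S,6R)-3-methyl-2-(3-methylbut-2-en-1-yl)-6-phenylcyclohex-3-en-1-yl]methanol, both carbinol epimers | COCOc1cc(OC)cc(OC)c1C(O)[C@@H]1[C@H](CC=C(C)C)C(C)=CC[C@H]1c1ccccc1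
F13 | step 14 | [2,4-dimethoxy-6-(methoxymethoxy)phenyl][(1R,2S,6R)-3-methyl-2-(3-methylbut-2-en-1-yl)-6-phenylcyclohex-3-en-1-yl]methanone | COCOc1cc(OC)cc(OC)c1C(=O)[C@@H]1[C@H](CC=C(C)C)C(C)=CC[C@H]1c1ccccc1
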